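**Retrosynthetic overview**
1. Target ⇒ (C2–Br, last-step electrophilic bromination) (R)-4-(5-bromo-1H-indol-3-yl)-2-aminoimidazoline.
2. Both heterocycles ⇒ (one flask) acyclic (E)-4-(bis-Boc-guanidino)but-2-enal + 4-bromophenylhydrazine: cut N3–C4 of the imidazoline (asymmetric 5-exo aza-Michael, sets C4) and the indole C3–C3a and N1–C2 bonds (Fischer).
3. Ring order in the forward direction: imidazoline first, then the pyrrole ring of the indole onto the bromobenzene ring.
4. Enal ⇒ cross-metathesis of N-allyl-bis-Boc-guanidine with crotonaldehyde ⇒ allylamine + bis-Boc-pyrazole-carboxamidine.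

Assumption: the single stereocentre is C4 of the imidazoline with the (R) configuration of the given SMILES; the two final aminoimidazolines are drawn as free bases although they are isolated as trifluoroacetate salts.

**Step 1**
Reactants: 1 allylamine; 2 N,N'-bis(tert-butoxycarbonyl)-1H-pyrazole-1-carboxamidine
Product: 3 N-allyl-N',N''-bis(tert-butoxycarbonyl)guanidine
Conditions: 1 (1.1 equiv), MeCN, rt, 12 h
Reagents that add atoms: none
Why: Guanylation (amidine transfer by addition–elimination) of a primary amine is fast and clean because pyrazole is a good leaving group and the two Boc groups activate the amidine carbon, and no stereocentre is formed.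

**Step 2**
Reactants: 3 N-allyl-N',N''-bis(tert-butoxycarbonyl)guanidine; 4 (E)-but-2-enal (crotonaldehyde)
Product: 5 N-[(2E)-4-oxobut-2-en-1-yl]-N',N''-bis(tert-butoxycarbonyl)guanidine
Conditions: 4 (5 equiv), second-generation Hoveyda–Grubbs catalyst RuCl2(H2IMes)(=CH-C6H4-2-OiPr) (5 mol %) [H2IMes = 1,3-dimesitylimidazolidin-2-ylidene], CH2Cl2, 40 °C, 6 h; product kept cold and used at once
Reagents that add atoms: none
Why: Olefin cross-metathesis of the terminal allyl group with excess crotonaldehyde is driven by loss of propene and gives the thermodynamically preferred (E)-enal, the carbamate-masked guanidine being too weakly basic to poison the ruthenium carbene, and no stereocentre is formed.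

**Step 3**
Reactants: 5 N-[(2E)-4-oxobut-2-en-1-yl]-N',N''-bis(tert-butoxycarbonyl)guanidine; 6 4-bromophenylhydrazine hydrochloride
Product: 10 (4R)-4-(5-bromo-1H-indol-3-yl)-4,5-dihydro-1H-imidazol-2-amine, via imidazolidine aldehyde 7 (not isolated), via Boc-protected hydrazone 8 (not isolated), via deprotected hydrazone 9 (not isolated)
Conditions: (R)-α,α-bis[3,5-bis(trifluoromethyl)phenyl]-2-pyrrolidinemethanol trimethylsilyl ether (20 mol %), PhCO2H (20 mol %), CHCl3, −40 °C, 36 h; then 6 (1.05 equiv), EtOH, −40 → 0 °C, 1 h; then evaporate CHCl3, 4 M HCl in dioxane/EtOH, rt, 2 h, then 75 °C, 3 h; RP-C18 (H2O/MeCN, 0.1 % TFA)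
Reagents that add atoms: none
Why: Proposed new method: the (R)-diarylprolinol silyl ether forms an (E)-iminium ion with the enal whose diarylmethyl silyl ether group blocks one face, so the tethered Boc-guanidine NH adds 5-exo-trig to the β-carbon from the open face and sets the (R) centre (closest known reaction: iminium-catalysed intramolecular aza-Michael addition of carbamates to enals), after which the β-amino aldehyde is trapped cold as its arylhydrazone, HCl removes both Boc groups, and heating drives a Fischer indole synthesis ([3,3]-sigmatropic shift of the ene-hydrazine, ring closure, loss of ammonia) in which the protonated guanidine is a poor leaving group and so holds the configuration.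

**Step 4**
Reactants: 10 (4R)-4-(5-bromo-1H-indol-3-yl)-4,5-dihydro-1H-imidazol-2-amine
Product: 11 (4R)-4-(2,5-dibromo-1H-indol-3-yl)-4,5-dihydro-1H-imidazol-2-amine
Conditions: trifluoroacetate salt of 10, NBS (1.0 equiv), AcOH, 15 °C → rt, dark, 1 h; RP-C18 (H2O/MeCN, 0.1 % TFA)
Reagents that add atoms: N-bromosuccinimide, O=C1CCC(=O)N1Br
Why: Electrophilic bromination of a 3-substituted indole in anhydrous acid goes through the 3-bromoindolenine, which rearranges to the 2-bromoindole, while the protonated guanidine and the 5-bromo benzene ring are deactivated and the C4 stereocentre is not involved.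

**Compound list**
1 | allylamine (prop-2-en-1-amine) | C=CCN | starting material
2 | N,N'-bis(tert-butoxycarbonyl)-1H-pyrazole-1-carboxamidine | CC(C)(C)OC(=O)NC(=NC(=O)OC(C)(C)C)n1cccn1 | starting material
3 | N-allyl-N',N''-bis(tert-butoxycarbonyl)guanidine | C=CCNC(=NC(=O)OC(C)(C)C)NC(=O)OC(C)(C)C | intermediate
4 | (E)-but-2-enal (crotonaldehyde) | C/C=C/C=O | starting material
5 | N-[(2E)-4-oxobut-2-en-1-yl]-N',N''-bis(tert-butoxycarbonyl)guanidine | O=C/C=C/CNC(=NC(=O)OC(C)(C)C)NC(=O)OC(C)(C)C | intermediate
6 | 4-bromophenylhydrazine hydrochloride | NNc1ccc(Br)cc1.Cl | starting material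
7 | tert-butyl (5R)-2-[(tert-butoxycarbonyl)imino]-5-(2-oxoethyl)imidazolidine-1-carboxylate | CC(C)(C)OC(=O)N=C1NC[C@@H](CC=O)N1C(=O)OC(C)(C)C | intermediate
8 | tert-butyl (5R)-5-{(2E)-2-[2-(4-bromophenyl)hydrazinylidene]ethyl}-2-[(tert-butoxycarbonyl)imino]imidazolidine-1-carboxylate | CC(C)(C)OC(=O)N=C1NC[C@@H](C/C=N/Nc2ccc(Br)cc2)N1C(=O)OC(C)(C)C | intermediate
9 | (4R)-4-{(2E)-2-[2-(4-bromophenyl)hydrazinylidene]ethyl}-4,5-dihydro-1H-imidazol-2-amine | NC1=N[C@H](C/C=N/Nc2ccc(Br)cc2)CN1 | intermediate
10 | (4R)-4-(5-bromo-1H-indol-3-yl)-4,5-dihydro-1H-imidazol-2-amine | NC1=N[C@H](c2c[nH]c3ccc(Br)cc23)CN1 | intermediate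
11 | (4R)-4-(2,5-dibromo-1H-indol-3-yl)-4,5-dihydro-1H-imidazol-2-amine | NC1=N[C@H](c2c(Br)[nH]c3ccc(Br)cc23)CN1 | target

**Total step count:** 4
**Longest linear sequence:** 4 steps (1 → 3 → 5 → 10 → 11)

**Steps most likely to fail**

Step 3 (highest risk). The Boc-guanidine may cyclise without the catalyst and give low ee. The β-amino aldehyde or its hydrazone may also lose configuration by retro-aza-Michael reaction in the acid stage, and the Fischer step is slowed by the bromo and guanidinium groups. The ee of 10 is checked by chiral HPLC and can be raised by one recrystallisation of its salt. The fallback sets out from 2 and comes back at 10. Compound 2 is condensed with aminoacetaldehyde dimethyl acetal (MeCN, rt) to give N-(2,2-dimethoxyethyl)-N',N''-bis(tert-butoxycarbonyl)guanidine F1. F1 and 5-bromoindole are then combined with a chiral phosphoric acid, 3,3'-bis(2,4,6-triisopropylphenyl)-1,1'-binaphthyl-2,2'-diyl hydrogen phosphate (10 mol %, toluene, 5 Å molecular sieves, 0 °C). The acid ionises the acetal and the Boc-NH closes the ring to tert-butyl 2-[(tert-butoxycarbonyl)imino]-5-methoxyimidazolidine-1-carboxylate F2 (not isolated). F2 loses methanol to a cyclic N-Boc-amidinium ion paired with the chiral phosphate, and Friedel–Crafts attack by C3 of the indole gives tert-butyl (5R)-5-(5-bromo-1H-indol-3-yl)-2-[(tert-butoxycarbonyl)imino]imidazolidine-1-carboxylate F3. The catalyst antipode that gives (5R)-F3 is chosen after the first run shows the sense of induction. TFA/CH2Cl2 removes both Boc groups and gives 10.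

Step 4. NBS may over-brominate (C6), oxidise the indole to an oxindole if water is present, or fragment the gramine-type side chain. The fallback sets out from 10 and comes back at 11. Boc2O (2.2 equiv, Et3N, CH2Cl2/DMF) converts 10 into tert-butyl (4R)-4-(5-bromo-1H-indol-3-yl)-2-[(tert-butoxycarbonyl)imino]imidazolidine-1-carboxylate F4. Iridium-catalysed C–H borylation ([Ir(OMe)(cod)]2, 4,4'-di-tert-butyl-2,2'-bipyridine, B2pin2, THF, 60 °C) goes to C2 of 3-substituted N–H indoles and leaves aryl bromides alone, giving tert-butyl (4R)-4-[5-bromo-2-(4,4,5,5-tetramethyl-1,3,2-dioxaborolan-2-yl)-1H-indol-3-yl]-2-[(tert-butoxycarbonyl)imino]imidazolidine-1-carboxylate F5. CuBr2 (3 equiv, MeOH/H2O, 60 °C) exchanges boron for bromine to give tert-butyl (4R)-4-(2,5-dibromo-1H-indol-3-yl)-2-[(tert-butoxycarbonyl)imino]imidazolidine-1-carboxylate F6. TFA/CH2Cl2 then gives 11.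

Step 2. The enal may cyclise (racemically) during metathesis or on silica, or the guanidine may slow the ruthenium catalyst. The fallback sets out from 3 and comes back at 5. Ozonolysis of 3 (O3, CH2Cl2, −78 °C, then Me2S) gives N-(2-oxoethyl)-N',N''-bis(tert-butoxycarbonyl)guanidine F7, which is used crude. Wittig olefination with (triphenylphosphoranylidene)acetaldehyde (toluene, 60 °C) extends it by two carbons to the (E)-enal 5 without any metal carbene.

**Further compounds**
F1 | step 3 | N-(2,2-dimethoxyethyl)-N',N''-bis(tert-butoxycarbonyl)guanidine | COC(CNC(=NC(=O)OC(C)(C)C)NC(=O)OC(C)(C)C)OC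
F2 | step 3 | tert-butyl 2-[(tert-butoxycarbonyl)imino]-5-methoxyimidazolidine-1-carboxylate | COC1CNC(=NC(=O)OC(C)(C)C)N1C(=O)OC(C)(C)C
F3 | step 3 | tert-butyl (5R)-5-(5-bromo-1H-indol-3-yl)-2-[(tert-butoxycarbonyl)imino]imidazolidine-1-carboxylate | CC(C)(C)OC(=O)N=C1NC[C@@H](c2c[nH]c3ccc(Br)cc23)N1C(=O)OC(C)(C)C
F4 | step 4 | tert-butyl (4R)-4-(5-bromo-1H-indol-3-yl)-2-[(tert-butoxycarbonyl)imino]imidazolidine-1-carboxylate | CC(C)(C)OC(=O)N=C1N[C@H](c2c[nH]c3ccc(Br)cc23)CN1C(=O)OC(C)(C)C
F5 | step 4 | tert-butyl (4R)-4-[5-bromo-2-(4,4,5,5-tetramethyl-1,3,2-dioxaborolan-2-yl)-1H-indol-3-yl]-2-[(tert-butoxycarbonyl)imino]imidazolidine-1-carboxylate | CC(C)(C)OC(=O)N=C1N[C@H](c2c(B4OC(C)(C)C(C)(C)O4)[nH]c3ccc(Br)cc23)CN1C(=O)OC(C)(C)C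
F6 | step 4 | tert-butyl (4R)-4-(2,5-dibromo-1H-indol-3-yl)-2-[(tert-butoxycarbonyl)imino]imidazolidine-1-carboxylate | CC(C)(C)OC(=O)N=C1N[C@H](c2c(Br)[nH]c3ccc(Br)cc23)CN1C(=O)OC(C)(C)C
F7 | step 2 | N-(2-oxoethyl)-N',N''-bis(tert-butoxycarbonyl)guanidine | O=CCNC(=NC(=O)OC(C)(C)C)NC(=O)OC(C)(C)C
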